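**Assumption:** the target SMILES has no stereocentres or stereodescriptors (C28H40O4, achiral; the 22-membered ansa ring is too large for stable planar chirality), so no asymmetric step is needed. The route is a design proposal and has not been run experimentally.

## Retrosynthetic overview

1. Target 8 ⇐ global O-demethylation of the tri-O-methyl macrocycle 7.
2. 7 ⇐ one-pot alkene hydrogenation and benzylic C–OH hydrogenolysis of the macrocyclic diol 6.
3. 6 ⇐ ring-closing metathesis of diene-diol 5 at the centre (C8–C9) of the C16 tether, forming the 22-membered ring.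
4. 5 ⇐ double addition of oct-7-enylmagnesium bromide to dialdehyde 3 (each CHO carbon becomes a benzylic chain terminus).
5. 3 ⇐ Ullmann diaryl ether coupling of 1 and 2. Both arenes are purchased; the diaryl ether is formed first and the macrocycle is the only ring built.

## Route

**Step 1**
Reactants: 1, 2-bromo-3,5-dimethoxybenzaldehyde (1.1 equiv); 2, 3-hydroxy-5-methoxybenzaldehyde
Product: 3, 2-(3-formyl-5-methoxyphenoxy)-3,5-dimethoxybenzaldehyde
Conditions: CuI (10–20 mol%), picolinic acid (20–40 mol%), K3PO4, DMSO, 90 °C, Ar
Reagents that add atoms: none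
Why: Cu-catalysed Ullmann diaryl ether synthesis; the ortho-CHO activates the hindered C–Br bond, neither aldehyde is enolisable, and the substitution pattern of ring B (OAr flanked by the future chain carbon and OMe) is fixed by the starting material.

**Step 2**
Reactants: 3, the dialdehyde; 4, 8-bromooct-1-ene (3 equiv, converted in situ to the Grignard reagent)
Product: 5, 1-{2-[3-(1-hydroxynon-8-en-1-yl)-5-methoxyphenoxy]-3,5-dimethoxyphenyl}non-8-en-1-ol (diastereomer mixture, inconsequential)
Conditions: 4, Mg, cat. I2, THF, reflux; then 3, THF, 0 °C → rt; aq. NH4Cl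
Reagents that add atoms: oct-7-en-1-ylmagnesium bromide, C=CCCCCCC[Mg]Br (from 4, BrCCCCCCC=C)
Why: Double Grignard addition to two non-enolisable aryl aldehydes gives two saturated C9 arms with terminal alkenes; aryl ethers are inert, and the carbinol stereocentres are removed in step 4.

**Step 3**
Reactants: 5, the diene-diol
Product: 6, 22-membered macrocyclic diol with one internal C=C (E/Z mixture), tri-O-methyl ether
Conditions: Grubbs II (5–10 mol%), 1,4-benzoquinone (10 mol%), CH2Cl2 (1 mM), 40 °C
Reagents that add atoms: none (ethylene is lost)
Why: Macrocyclic ring-closing metathesis of two unhindered terminal alkenes held by the diaryl ether hinge; with no styrenyl alkenes present there is no ring-contraction pathway, and the remote free alcohols are tolerated. The 9 + 9 − 2 carbons give exactly the C16 bridge, and the E/Z ratio is irrelevant.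

**Step 4**
Reactants: 6, the macrocyclic ene-diol
Product: 7, tri-O-methylgrevirobstol B (saturated C16-bridged diaryl ether)
Conditions: H2 (3–4 atm), 10% Pd/C, EtOAc–AcOH, cat. HClO4, rt → 40 °C
Reagents that add atoms: none (H2 only)
Why: Catalytic hydrogenation saturates the alkene, and acid-promoted Pd hydrogenolysis cleaves both secondary benzylic C–OH bonds, as in the classical carbinol route to 5-alkylresorcinol ethers; aryl methyl ethers and the diaryl ether survive.

**Step 5**
Reactants: 7, the trimethyl ether
Product: 8, grevirobstol B
Conditions: BBr3 (7 equiv), CH2Cl2, −78 °C → rt; MeOH then H2O, under Ar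
Reagents that add atoms: none
Why: Lewis-acid-mediated aryl methyl ether cleavage removes all three methyl groups, while the diaryl ether C–O bonds and the alkyl bridge are inert to BBr3.

## Compound list

1 | 2-bromo-3,5-dimethoxybenzaldehyde | O=Cc1cc(OC)cc(OC)c1Br | starting material
2 | 3-hydroxy-5-methoxybenzaldehyde | O=Cc1cc(O)cc(OC)c1 | starting material
3 | 2-(3-formyl-5-methoxyphenoxy)-3,5-dimethoxybenzaldehyde | O=Cc1cc(OC)cc(OC)c1Oc1cc(C=O)cc(OC)c1 | intermediate
4 | 8-bromooct-1-ene | BrCCCCCCC=C | starting material
5 | 1-{2-[3-(1-hydroxynon-8-en-1-yl)-5-methoxyphenoxy]-3,5-dimethoxyphenyl}non-8-en-1-ol | C=CCCCCCCC(O)c1cc(OC)cc(OC)c1Oc1cc(cc(OC)c1)C(O)CCCCCCC=C | intermediate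
6 | macrocyclic ene-diol, tri-O-methyl (22-membered, E/Z mixture) | COc1cc2cc(c1)Oc1c(OC)cc(OC)cc1C(O)CCCCCCC=CCCCCCCC2O | intermediate
7 | tri-O-methylgrevirobstol B | COc1cc2cc(c1)Oc1c(OC)cc(OC)cc1CCCCCCCCCCCCCCCC2 | intermediate
8 | grevirobstol B | Oc1cc2cc(c1)Oc1c(O)cc(O)cc1CCCCCCCCCCCCCCCC2 | target

## Summary

Total steps: 5 (the Grignard reagent is generated in situ in step 2).
Longest linear sequence: 5 steps.

Steps most likely to fail, with fallbacks:

- **Step 1 (Ullmann coupling of a di-ortho-substituted, electron-rich aryl bromide).** Fallback: reverse the polarity. Make 2-hydroxy-3,5-dimethoxybenzaldehyde by ortho-formylation of 2,4-dimethoxyphenol (MgCl2, Et3N, paraformaldehyde) and join it to (3-formyl-5-methoxyphenyl)boronic acid by Chan–Lam coupling (Cu(OAc)2, pyridine, air) to reach the same dialdehyde 3.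
- **Step 3 (macrocyclic RCM: oligomerisation or olefin migration).** Fallback: change the ring-closing bond. Link the two arenes through the C16 chain first (same Grignard chemistry on the separate aldehydes, then cross-metathesis and reduction) and close the 22-membered ring last by intramolecular Ullmann etherification at high dilution.
- **Step 4 (incomplete hydrogenolysis of the two benzylic alcohols).** Fallback: remove the oxygens by elimination instead. Dehydrate 6 with p-TsOH in toluene (Dean–Stark) to the bis-styrenyl triene, then hydrogenate all C=C bonds (H2, Pd/C) to give 7.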